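## Retrosynthetic overview

1. The 1',5'-epoxide and the absolute configuration come last, from a catalyst-controlled Shi epoxidation of the racemic dimer 16 run as a kinetic resolution; the C1–OH comes from aerobic γ-oxygenation of the β,γ-enone 14.
2. The spiro-cyclohexene (C5–C13' and C3–C11') is cut to two molecules of racemic 8-epi-xanthatin 13, joined by a SmI2-catalysed radical-anion (4+2) annulation in which opposite enantiomers pair.
3. 13 comes from enol triflate 11 and methyl vinyl ketone (Heck); the α-methylene group comes from a malonate-derived carboxyl.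
4. The cis-fused lactone comes from a Mn(OAc)3 radical annulation of dienol 4 with a malonate half ester; C10 is set by convex-face hydrogenation.
5. The seven-membered ring is bought as tropone; ring order: carbocycle, then lactone, then cyclohexene (dimerisation), then epoxide.

Assumptions: xanthanolide numbering (C1–C15, primes for the epoxide-bearing half) is used throughout. Racemic compounds are drawn as the enantiomer that ends up in the target. The tert-butyl group of 5 is a carboxyl protecting group on malonic acid.

## Route

Step 1
Reactants: 1 tropone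
Product: 3 2-methylcyclohepta-2,4-dien-1-one, via 2-methylcyclohepta-3,5-dien-1-one 2 (not isolated)
Conditions: MeMgBr, THF, −78 °C; H2O; then DBU (0.1 equiv), CH2Cl2, 25 °C
Reagents that add atoms: methylmagnesium bromide, C[Mg]Br
Why: Grignard reagents add to tropone in 1,8-fashion at C2, and DBU then moves the skipped diene by dienolisation into the fully conjugated, more substituted 2-methyl-2,4-dienone, which has no stereocentre.

Step 2
Reactants: 3 2-methylcyclohepta-2,4-dien-1-one
Product: 4 rac-2-methylcyclohepta-2,4-dien-1-ol
Conditions: NaBH4, CeCl3·7H2O, MeOH, 0 °C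
Reagents that add atoms: none
Why: Luche reduction gives clean 1,2-reduction of the dienone; the racemic carbinol centre is erased again in step 4.

Step 3
Reactants: 4 rac-2-methylcyclohepta-2,4-dien-1-ol; 5 malonic acid mono-tert-butyl ester
Product: 6 rac-tert-butyl 6-hydroxy-7-methyl-2-oxo-3,3a,4,5,6,8a-hexahydro-2H-cyclohepta[b]furan-3-carboxylate (cis ring fusion; epimers at C3 and C6)
Conditions: Mn(OAc)3·2H2O (2.2 equiv), KOAc, AcOH, 25–40 °C
Reagents that add atoms: none
Why: Oxidative radical γ-lactone annulation of a 1,3-diene: Mn(OAc)3 turns the half ester into an electrophilic radical that adds to the unsubstituted diene terminus C7, the allyl radical is oxidised to the cation, and the carboxylate closes on the adjacent C8, which in a five/seven bicycle can only give the cis-fused lactone (KOAc buffer keeps the dienol from ionising).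

Step 4
Reactants: 6 hydroxy lactone ester
Product: 7 rac-tert-butyl 7-methyl-2,6-dioxo-3,3a,4,5,6,8a-hexahydro-2H-cyclohepta[b]furan-3-carboxylate (cis ring fusion)
Conditions: MnO2, CH2Cl2, 25 °C
Reagents that add atoms: none
Why: MnO2 oxidises the secondary allylic alcohol selectively to the enone and removes the C1 epimer mixture.

Step 5
Reactants: 7 enone lactone ester
Product: 8 rac-tert-butyl 7-methyl-2,6-dioxooctahydro-2H-cyclohepta[b]furan-3-carboxylate (H7, H8 and H10 all cis)
Conditions: H2 (1 atm), 5% Rh/Al2O3, EtOAc, 25 °C
Reagents that add atoms: none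
Why: Heterogeneous hydrogenation adds both hydrogens to the enone C=C from the convex face of the cis-fused bicycle (the face of H7 and H8), which sets C10 with H10 cis to H7/H8; Rh/Al2O3 is chosen to limit hydrogenolysis of the allylic lactone C–O bond.

Step 6
Reactants: 8 keto lactone ester
Product: 9 rac-tert-butyl 7-methyl-2-oxo-6-(trifluoromethylsulfonyloxy)-3,3a,4,7,8,8a-hexahydro-2H-cyclohepta[b]furan-3-carboxylate
Conditions: LDA (2.2 equiv), THF, −78 °C; PhNTf2 (1.1 equiv); H2O
Reagents that add atoms: N-phenylbis(trifluoromethanesulfonimide), O=S(=O)(N(c1ccccc1)S(=O)(=O)C(F)(F)F)C(F)(F)F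
Why: Kinetic enol triflate formation: the first equivalent of LDA parks the acidic malonate-type C–H as its enolate, the second removes the kinetically favoured proton at the unsubstituted α-carbon C5, and O-triflation of that enolate fixes the C1=C5 double bond without touching C10.

Step 7
Reactants: 9 enol triflate ester
Product: 11 rac-7-methyl-3-methylidene-2-oxo-3,3a,4,7,8,8a-hexahydro-2H-cyclohepta[b]furan-6-yl trifluoromethanesulfonate, via lactone acid 10 (not isolated)
Conditions: TFA, CH2Cl2, 0 °C; evaporate; Et2NH, 37% aq. HCHO, THF, 50 °C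
Reagents that add atoms: formaldehyde, C=O
Why: Decarboxylative methylenation: TFA cleaves the tert-butyl ester, and the α-carboxy lactone undergoes Mannich condensation with formaldehyde and Et2NH followed by loss of CO2 and amine to give the α-methylene lactone, under conditions that leave the enol triflate intact.

Step 8
Reactants: 11 methylene lactone triflate; 12 methyl vinyl ketone (5 equiv)
Product: 13 rac-8-epi-xanthatin (7R*,8R*,10S*)
Conditions: Pd(OAc)2 (5 mol%), PPh3 (10 mol%), Et3N, DMF, 60 °C
Reagents that add atoms: none
Why: Heck reaction: zerovalent palladium inserts into the enol triflate, adds across the unhindered monosubstituted alkene of excess 12, and β-hydride elimination gives the (E)-dienone, while the 1,1-disubstituted methylene lactone reacts much more slowly.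

Step 9
Reactants: 13 rac-8-epi-xanthatin (two molecules)
Product: 14 rac-unlike dimer with C1=C2 and C3–H (upper half 7R*,8R*,10S*; lower half 7'S*,8'S*,10'R*; spiro at C11')
Conditions: SmI2 (0.25 equiv), THF (0.5 M), 45 °C, Ar, to about 60% conversion
Reagents that add atoms: none
Why: Proposed new method: SmI2 reversibly reduces the dienone of one molecule to a samarium-bound pentadienyl ketyl radical whose δ-terminus C5 adds (Giese-type, on the face cis to the C10 methyl) to the CH2 of the methylene lactone of a second molecule; the tertiary α-lactone radical then closes 6-exo onto C3 of the trivalent-samarium dienolate through a chair with the bulky C7' equatorial and attack on the convex face of the acceptor bicycle, and the new ketyl hands the electron back so that divalent samarium turns over; the closest known reactions are SmI2-catalysed radical-relay couplings of ketones with alkenes and radical-anion enone cycloadditions; pairing of opposite enantiomers gives racemic 14, which is separated from the like-paired diastereomer, and a C3 epimer would converge in step 10.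

Step 10
Reactants: 14 rac-unlike dimer
Product: 16 rac-1-hydroxy-2-ene dimer (OH anti to H5), via hydroperoxide 15 (not isolated)
Conditions: O2 (1 atm), DBU (0.2 equiv), MeCN, 0 °C; then PPh3
Reagents that add atoms: dioxygen, O=O
Why: Vinylogous autoxidation of a β,γ-unsaturated ketone: DBU removes the doubly activated C3–H and the dienolate combines with triplet O2 by electron transfer and radical recombination at the γ-carbon C1, O2 entering axially, anti to H5 and to the axial lactone carbonyl on C11', so the trans-fused tertiary hydroperoxide forms and PPh3 reduces it to the alcohol.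

Step 11
Reactants: 16 rac-1-hydroxy-2-ene dimer
Product: 17 target CNP0177598.2
Conditions: D-fructose-derived Shi ketone (0.3 equiv), Oxone (2KHSO5·KHSO4·K2SO4, 0.6 equiv KHSO5), K2CO3, Bu4NHSO4, MeCN–CH2(OMe)2–aq. Na2B4O7 buffer (pH 10.5), −10 °C, to about 45% conversion
Reagents that add atoms: potassium peroxymonosulfate, [K+].[O-]S(=O)(=O)OO
Why: Shi epoxidation run as a kinetic resolution: the dioxirane attacks the only electron-rich alkene (trisubstituted C1'=C5') through the spiro transition state that gives the (1'R,5'R) oxide, and this face is the open one anti to the C10' methyl only in the enantiomer of 16 with the (7'S,8'S,10'R) lower half, which is converted to 17 while the other enantiomer is left behind and removed by chromatography.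

## Compound list

1 | tropone (cyclohepta-2,4,6-trien-1-one) | O=C1C=CC=CC=C1 | starting material
2 | rac-2-methylcyclohepta-3,5-dien-1-one | CC1C=CC=CCC1=O | intermediate
3 | 2-methylcyclohepta-2,4-dien-1-one | CC1=CC=CCCC1=O | intermediate
4 | rac-2-methylcyclohepta-2,4-dien-1-ol | CC1=CC=CCCC1O | intermediate
5 | malonic acid mono-tert-butyl ester (tert-butyl is a protecting group) | CC(C)(C)OC(=O)CC(O)=O | starting material
6 | rac-tert-butyl 6-hydroxy-7-methyl-2-oxo-3,3a,4,5,6,8a-hexahydro-2H-cyclohepta[b]furan-3-carboxylate (cis-fused; epimers at C3 and C6) | CC1=C[C@@H]2[C@H](CCC1O)C(C(=O)OC(C)(C)C)C(=O)O2 | intermediate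
7 | rac-tert-butyl 7-methyl-2,6-dioxo-3,3a,4,5,6,8a-hexahydro-2H-cyclohepta[b]furan-3-carboxylate (cis-fused) | CC1=C[C@@H]2[C@H](CCC1=O)C(C(=O)OC(C)(C)C)C(=O)O2 | intermediate
8 | rac-tert-butyl 7-methyl-2,6-dioxooctahydro-2H-cyclohepta[b]furan-3-carboxylate (H7, H8, H10 all cis) | C[C@H]1C[C@@H]2[C@H](CCC1=O)C(C(=O)OC(C)(C)C)C(=O)O2 | intermediate
9 | rac-tert-butyl 7-methyl-2-oxo-6-(trifluoromethylsulfonyloxy)-3,3a,4,7,8,8a-hexahydro-2H-cyclohepta[b]furan-3-carboxylate | C[C@H]1C[C@@H]2[C@H](CC=C1OS(=O)(=O)C(F)(F)F)C(C(=O)OC(C)(C)C)C(=O)O2 | intermediate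
10 | rac-7-methyl-2-oxo-6-(trifluoromethylsulfonyloxy)-3,3a,4,7,8,8a-hexahydro-2H-cyclohepta[b]furan-3-carboxylic acid | C[C@H]1C[C@@H]2[C@H](CC=C1OS(=O)(=O)C(F)(F)F)C(C(O)=O)C(=O)O2 | intermediate
11 | rac-7-methyl-3-methylidene-2-oxo-3,3a,4,7,8,8a-hexahydro-2H-cyclohepta[b]furan-6-yl trifluoromethanesulfonate | C[C@H]1C[C@@H]2[C@H](CC=C1OS(=O)(=O)C(F)(F)F)C(=C)C(=O)O2 | intermediate
12 | methyl vinyl ketone (but-3-en-2-one) | CC(=O)C=C | starting material
13 | rac-8-epi-xanthatin (7R*,8R*,10S*) | C[C@H]1C[C@@H]2[C@H](CC=C1/C=C/C(C)=O)C(=C)C(=O)O2 | intermediate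
14 | rac-unlike dimer, β,γ-enone (C1=C2, C3–H with H3 cis to H5; lower half still the (E)-dienone) | C=C1C(=O)O[C@@H]2C[C@H](C)C3=C[C@H](C(C)=O)[C@]4(C[C@@H]3C[C@H]12)C(=O)O[C@H]1C[C@@H](C)C(/C=C/C(C)=O)=CC[C@H]14 | intermediate
15 | rac-C1 hydroperoxide of the dimer (C2=C3 enone) | C=C1C(=O)O[C@@H]2C[C@H](C)[C@@]3(OO)C=C(C(C)=O)[C@]4(C[C@@H]3C[C@H]12)C(=O)O[C@H]1C[C@@H](C)C(/C=C/C(C)=O)=CC[C@H]14 | intermediate
16 | rac-1-hydroxy-2-ene dimer (target without the epoxide) | C=C1C(=O)O[C@@H]2C[C@H](C)[C@@]3(O)C=C(C(C)=O)[C@]4(C[C@@H]3C[C@H]12)C(=O)O[C@H]1C[C@@H](C)C(/C=C/C(C)=O)=CC[C@H]14 | intermediate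
17 | CNP0177598.2 | C=C1C(=O)O[C@@H]2C[C@H](C)[C@@]3(O)C=C(C(C)=O)[C@]4(C[C@@H]3C[C@H]12)C(=O)O[C@H]1C[C@@H](C)[C@]2(/C=C/C(C)=O)O[C@@H]2C[C@H]14 | target

## Step count and risks

Total step count: 11. Longest linear sequence: 11 steps (1 to 17); 5 and 12 are bought.

The three steps most likely to fail are steps 9, 3 and 11.

Step 9 is unprecedented: the ketyl radical could couple through C2 or the carbonyl carbon instead of C5, the s-trans radical anion could close to a cyclobutane, the C5 face selectivity is assumed, and the product can be reduced again and oligomerise. The fallback sets out from 13 and comes back at 14: rac-8-epi-xanthatin is dimerised by a thermal Diels–Alder reaction (2 M in toluene with a trace of BHT, 100–110 °C), a concerted exo cycloaddition that gives the same racemic unlike dimer 14 beside its like-paired diastereomer; this fallback makes no new compound (F0).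

Step 3 may suffer from ionisation of the dienol in acetic acid or from competing attack at the methyl-bearing diene terminus. The fallback sets out from 3 and comes back at 7, by-passing 4 and 6. Sodium di-tert-butyl malonate is added 1,6 to dienone 3 in THF at −40 °C with kinetic α-protonation to give di-tert-butyl 2-(4-methyl-5-oxocyclohept-2-en-1-yl)malonate F1. Iodolactonisation (I2, NaHCO3, MeCN, 0 °C), in which one tert-butyl ester closes on C8, then gives the cis-fused iodolactone F2, and Et3N eliminates hydrogen iodide across C9–C10 to give enone 7.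

Step 11 needs a good selectivity factor on a late, valuable racemate, and the matched face rests on analogy with 1-aryl- and 1-alkenyl-cycloalkenes. The fallback sets out from 16 and comes back at 17: racemic 16 is resolved by preparative chromatography on a chiral stationary phase (supercritical CO2/MeOH) to give the single enantiomer of the 1-hydroxy-2-ene dimer F3 (upper half 7R,8R,10S; lower half 7'S,8'S,10'R), and dimethyldioxirane (acetone, −20 °C) then epoxidises C1'=C5' under substrate control, anti to the C10' methyl, to give 17.

Further compounds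
F0 | step 9 | none | none
F1 | step 3 | rac-di-tert-butyl 2-(4-methyl-5-oxocyclohept-2-en-1-yl)malonate (epimers at the methyl-bearing carbon) | CC1C=C[C@H](CCC1=O)C(C(=O)OC(C)(C)C)C(=O)OC(C)(C)C
F2 | step 3 | rac-tert-butyl 8-iodo-7-methyl-2,6-dioxooctahydro-2H-cyclohepta[b]furan-3-carboxylate (cis-fused, iodine trans to the lactone oxygen) | CC1[C@H](I)[C@@H]2[C@H](CCC1=O)C(C(=O)OC(C)(C)C)C(=O)O2
F3 | step 11 | single enantiomer of the 1-hydroxy-2-ene dimer (7R,8R,10S; 7'S,8'S,10'R) | C=C1C(=O)O[C@@H]2C[C@H](C)[C@@]3(O)C=C(C(C)=O)[C@]4(C[C@@H]3C[C@H]12)C(=O)O[C@H]1C[C@@H](C)C(/C=C/C(C)=O)=CC[C@H]14
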